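**Plan**
1. Numbering: N–C1–C2–C3=C4, C5(=O), C6H2, C7H, C8H2, C15(Me)(OAc), C14H2, C13H(OAc), quaternary C12, C11–C10–C9–N. β is the face of the six-membered ring that carries C6 (on C7) and C4 (on C12). α is the face of H7 and C11.
2. Enabling feature: the triad C5(=O)–C4(=C3)–C12. This is a 2-alkylidenecyclopentanone (ring C4–C5–C6–C7–C12) whose alkylidene carbon C4 is bonded to quaternary C12, and whose C3=C4 bond lies inside the azonane with C2 cis to C12. It is the retron of a 1,2-shift in a 1-alkynylcyclobutanol, and a cyclic alkyne can only deliver this cis geometry.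
3. Cuts, in retrosynthetic order: N–Ns; C4–C12, redrawn as C5–C12 (cyclopentanone → cyclobutanol C5–C6–C7–C12, azonane → ten-membered azacycloalkyne); N–C9 and N–C1 (Mitsunobu); C4–C5 (acetylide addition); C15–O (C–H hydroxylation); C5–C12 and C6–C7 (enone–allene [2+2]); C11–C12 (Suzuki–Miyaura).
4. Forward order: six-membered ring (bought) → cyclobutane → ten-membered ring → five- and nine-membered rings together in one gold-catalysed shift → free N–H.
5. Stereochemistry: C15 comes from (R)-5-methylcyclohex-2-enone and steers the [2+2], which sets C7 and C12. C13 is set by CBS reduction and C15–O by retentive C–H insertion. C12 migrates with retention, and the alkene geometry follows from anti migration.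

Key step: step 13

Assumption: (R)-5-methylcyclohex-2-en-1-one (1) is taken as a catalogue compound.

Step 1
Reactants: 1 (R)-5-methylcyclohex-2-en-1-one
Product: 2 (R)-2-iodo-5-methylcyclohex-2-en-1-one
Conditions: I2 (1.5 equiv), pyridine–CH2Cl2 (1:1), 0 °C → rt
Reagents that add atoms: iodine `II`
Why: α-Iodination of an enone by addition–elimination (pyridine adds to C7, the enolate is iodinated at C12, pyridine leaves; Baylis–Hillman-type mechanism) is routine for cyclohexenones and does not touch C15.

Step 2
Reactants: 2 (R)-2-iodo-5-methylcyclohex-2-en-1-one; 3 allyl acetate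
Product: 5 3-[(4R)-4-methyl-6-oxocyclohex-1-en-1-yl]propyl acetate, via B-(3-acetoxypropyl)-9-BBN 4 (not isolated)
Conditions: 3, 9-BBN-H, THF, 0 °C → rt; then 2, Pd(dppf)Cl2 (5 mol %), AsPh3 (5 mol %), Cs2CO3, DMF–H2O, rt
Reagents that add atoms: none
Why: Anti-Markovnikov hydroboration of 3 followed by B-alkyl Suzuki–Miyaura coupling with the 2-iodoenone forms C11–C12 at sp2 carbon under mild aqueous base at room temperature, which leaves the acetate, the enone and C15 unchanged.

Step 3
Reactants: 5 3-[(4R)-4-methyl-6-oxocyclohex-1-en-1-yl]propyl acetate; 6 allene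
Product: 7 head-to-head photoadduct (cis-fused 1-(3-acetoxypropyl)-4-methyl-8-methylidenebicyclo[4.2.0]octan-2-one; C5=CH2 and C6 on the β face; 15-Me and C11 chain on the α face)
Conditions: hν (medium-pressure Hg lamp, Pyrex filter), 6 (excess), CH2Cl2, −78 °C
Reagents that add atoms: none
Why: Enone–allene [2+2] photocycloaddition gives the head-to-head adduct (central allene carbon C5 on the α-carbon C12, CH2 C6 on the β-carbon C7); C7 should bond axially on the half-chair that holds the 15-methyl group equatorial, that is anti to the methyl group, and the 1,4-diradical closes to the cis ring fusion, so C7 and C12 are set relative to C15.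

Step 4
Reactants: 7 head-to-head photoadduct
Product: 8 13β-alcohol (13S; other centres as in 7)
Conditions: (R)-2-methyl-CBS-oxazaborolidine (1.0 equiv), BH3·SMe2 (1.0 equiv, slow addition), THF, −20 °C; MeOH quench
Reagents that add atoms: none
Why: The Corey–Bakshi–Shibata reduction distinguishes the large quaternary C12 from the small C14H2, so the (R)-catalyst should deliver hydride to the α face and give the 13β alcohol under reagent control for a ketone whose two faces differ little; the catalyst–borane complex reduces the ketone faster than it hydroborates the 1,1-disubstituted alkene.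

Step 5
Reactants: 8 13β-alcohol
Product: 9 9,13β-diacetate (C5=CH2 retained)
Conditions: Ac2O, Et3N, DMAP (cat.), CH2Cl2, rt
Reagents that add atoms: acetic anhydride `CC(=O)OC(C)=O`
Why: DMAP-catalysed acylation installs at C13 the acetate that the target keeps, and this acetate deactivates C13–H for step 7.

Step 6
Reactants: 9 9,13β-diacetate
Product: 10 cyclobutanone 9,13β-diacetate (C5=O; 15β-H)
Conditions: O3, CH2Cl2, −78 °C; then PPh3, −78 °C → rt
Reagents that add atoms: ozone `[O-][O+]=O`
Why: Ozonolysis with reductive work-up cleaves the only C=C bond to the cyclobutanone, and because C12 is quaternary the β-acetoxy ketone cannot eliminate.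

Step 7
Reactants: 10 cyclobutanone 9,13β-diacetate
Product: 11 15β-hydroxy cyclobutanone 9,13β-diacetate (15α-Me)
Conditions: methyl(trifluoromethyl)dioxirane (TFDO, solution in CF3COCH3, 1.5 equiv), CH2Cl2, −20 → 0 °C
Reagents that add atoms: methyl(trifluoromethyl)dioxirane `CC1(OO1)C(F)(F)F`
Why: Dioxirane C–H hydroxylation inserts oxygen with retention into the most electron-rich accessible tertiary C–H bond: C15–H is equatorial in the chair that keeps 13-OAc and C6 equatorial, the only other tertiary C–H (C7–H) is a cyclobutane bridgehead bond β to the ketone, and the C–H bonds next to acetoxy groups are deactivated, so the hydroxyl takes the β position of the hydrogen.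

Step 8
Reactants: 11 15β-hydroxy cyclobutanone 9,13β-diacetate
Product: 12 cyclobutanone 9,13β,15β-triacetate
Conditions: Ac2O (5 equiv), DMAP (1 equiv), Et3N, CH2Cl2, 40 °C
Reagents that add atoms: acetic anhydride `CC(=O)OC(C)=O`
Why: Acylation of a tertiary alcohol with Ac2O and a full equivalent of DMAP (nucleophilic catalysis) is slow but standard, and no other group in 11 is acylated.

Step 9
Reactants: 12 cyclobutanone 9,13β,15β-triacetate; 13 but-3-yn-1-ol
Product: 15 alkynylcyclobutanol (4-hydroxybut-1-ynyl on C5 on the convex face cis to the C11 chain and H7; C5–OH on the concave face), via dilithiated but-3-yn-1-ol 14 (not isolated)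
Conditions: 13 (1.5 equiv), n-BuLi (3.0 equiv), THF, −78 → −20 °C; then 12, THF, −78 °C; sat. aq. NH4Cl at −78 °C
Reagents that add atoms: none
Why: 1,2-Addition of a lithium acetylide to a strained cyclobutanone at −78 °C is much faster than attack on acetates, and approach from the convex face (the concave face is roofed by the six-membered ring and the 13β-acetate) places the alkyne cis to the C11 chain at C5, a temporary stereocentre that step 13 erases.

Step 10
Reactants: 15 alkynylcyclobutanol; 16 2-nitrobenzenesulfonamide
Product: 17 nosylamide (C1–NHNs; C9–OAc retained)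
Conditions: 16 (3 equiv), PPh3, DIAD, THF, 0 °C → rt
Reagents that add atoms: none
Why: In this Fukuyama–Mitsunobu alkylation the acidic sulfonamide, used in excess to stop at monoalkylation, displaces the activated primary C1 hydroxyl by SN2, while the tertiary C5 hydroxyl is not activated.

Step 11
Reactants: 17 nosylamide
Product: 18 hydroxy nosylamide (C9–OH free; 13β- and 15β-acetates retained)
Conditions: K2CO3 (1.2 equiv), MeOH, −10 → 0 °C, stopped when 17 is consumed
Reagents that add atoms: none
Why: Base-catalysed transesterification discriminates by steric access, so the unhindered primary acetate should be methanolysed well before the neopentyl-type secondary acetate next to quaternary C12 and the tertiary acetate.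

Step 12
Reactants: 18 hydroxy nosylamide
Product: 19 ten-membered azacycloalkyne (ring C12–C5–C4≡C3–C2–C1–N(Ns)–C9–C10–C11; cis-fused to the cyclobutanol at C5–C12)
Conditions: PPh3, DIAD, toluene–THF, slow addition of 18 to a final 0.002 M, rt
Reagents that add atoms: none
Why: Intramolecular Fukuyama–Mitsunobu alkylation of nosylamides is an established closure of medium rings, including ten-membered rings that hold alkynes; here the four collinear atoms remove transannular contacts, the cis placement of both arms on the cyclobutane brings C9 near N, and the tertiary C5–OH is trans to the C11 chain and could form a tetrahydropyran only through a strained trans 6-4 fusion.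

Step 13
Reactants: 19 ten-membered azacycloalkyne
Product: 21 N-nosyl azonane enone (target skeleton with N–Ns), via vinylgold ketone 20 (not isolated)
Conditions: (4-CF3C6H4)3PAuCl (5 mol %), AgSbF6 (5 mol %), dry CH2Cl2, rt
Reagents that add atoms: none
Why: Proposed new method: the cationic monovalent gold complex binds the bent C3≡C4 bond of 19 on the outer, convex side of the ten-membered ring, the C5–C12 σ bond (pushed by the lone pair of the C5 hydroxyl) shifts to C4 anti to gold, and loss of the hydroxyl proton followed by protodeauration of vinylgold ketone 20 gives 21 and returns the catalyst. The closest known reaction type is the gold-catalysed ring expansion of 1-alkynylcyclobutanols to 2-alkylidenecyclopentanones, known for alkynes outside a ring; new here is that the alkyne and the migrating carbon sit in the same medium ring, where release of cyclobutane strain and of cycloalkyne bending strain should compensate for the lower reactivity of a dialkyl alkyne. Both rings close through the single new C4–C12 bond by a suprafacial 1,2-alkyl shift (a semipinacol step, not an end-to-end cyclisation): the four-membered ring C5–C6–C7–C12 grows to the five-membered ring C4–C5–C6–C7–C12 while the ten-membered ring expels C5 and contracts to the azonane. No new sp3 stereocentre forms: C12 migrates with retention and carries over its configuration from step 3, C5 becomes the planar carbonyl carbon, and the C3=C4 geometry (C2 cis to C12, H cis to C5) follows from anti addition of C12 and gold and is the one the nine-membered ring accepts. The step needs migration of C12 rather than C6 and a shift faster than Meyer–Schuster rearrangement, alkyne hydration or heteroatom attack: quaternary C12 is the better migrating group and a C6 shift would leave an E alkene inside a ten-membered ring, the medium is dry, and the nitrogen is a tertiary sulfonamide that cannot add to the alkyne.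

Step 14
Reactants: 21 N-nosyl azonane enone
Product: 22 target CNP0120442.1
Conditions: PhSH (2 equiv), K2CO3, MeCN, rt
Reagents that add atoms: none
Why: In the Fukuyama denosylation thiolate adds to the nitroarene (Meisenheimer complex, SNAr), SO2 is lost and the secondary amine is freed under mild base that spares both acetates, while thiol addition to the hindered trisubstituted enone is reversible.

**Compound list**
1 | (R)-5-methylcyclohex-2-en-1-one | `C[C@@H]1CC=CC(=O)C1` | starting material
2 | (R)-2-iodo-5-methylcyclohex-2-en-1-one | `C[C@@H]1CC=C(I)C(=O)C1` | intermediate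
3 | allyl acetate | `C=CCOC(C)=O` | starting material
4 | B-(3-acetoxypropyl)-9-borabicyclo[3.3.1]nonane | `CC(=O)OCCCB1C2CCCC1CCC2` | intermediate
5 | 3-[(4R)-4-methyl-6-oxocyclohex-1-en-1-yl]propyl acetate | `C[C@@H]1CC=C(CCCOC(C)=O)C(=O)C1` | intermediate
6 | allene (propa-1,2-diene) | `C=C=C` | starting material
7 | head-to-head photoadduct; cis-fused 1-(3-acetoxypropyl)-4-methyl-8-methylidenebicyclo[4.2.0]octan-2-one; C5=CH2 and C6 β; 15-Me and C11 chain α | `O=C1C[C@H](C)C[C@H]2CC(=C)[C@]21CCCOC(C)=O` | intermediate
8 | 13β-alcohol (13S) derived from 7 | `O[C@H]1C[C@H](C)C[C@H]2CC(=C)[C@]21CCCOC(C)=O` | intermediate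
9 | 9,13β-diacetate with C5=CH2 | `CC(=O)O[C@H]1C[C@H](C)C[C@H]2CC(=C)[C@]21CCCOC(C)=O` | intermediate
10 | cyclobutanone 9,13β-diacetate (C5=O; 15β-H; 15α-Me) | `CC(=O)O[C@H]1C[C@H](C)C[C@H]2CC(=O)[C@]21CCCOC(C)=O` | intermediate
11 | 15β-hydroxy cyclobutanone 9,13β-diacetate (15α-Me) | `CC(=O)O[C@H]1C[C@@](C)(O)C[C@H]2CC(=O)[C@]21CCCOC(C)=O` | intermediate
12 | cyclobutanone 9,13β,15β-triacetate | `CC(=O)O[C@H]1C[C@@](C)(OC(C)=O)C[C@H]2CC(=O)[C@]21CCCOC(C)=O` | intermediate
13 | but-3-yn-1-ol | `C#CCCO` | starting material
14 | dilithiated but-3-yn-1-ol | `[Li]C#CCCO[Li]` | intermediate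
15 | alkynylcyclobutanol; 4-hydroxybut-1-ynyl on C5 cis to the C11 chain; C5–OH on the concave face | `CC(=O)O[C@H]1C[C@@](C)(OC(C)=O)C[C@H]2C[C@](O)(C#CCCO)[C@]21CCCOC(C)=O` | intermediate
16 | 2-nitrobenzenesulfonamide | `NS(=O)(=O)c1ccccc1[N+](=O)[O-]` | starting material
17 | nosylamide (C1–NHNs; C9–OAc) | `CC(=O)O[C@H]1C[C@@](C)(OC(C)=O)C[C@H]2C[C@](O)(C#CCCNS(=O)(=O)c3ccccc3[N+](=O)[O-])[C@]21CCCOC(C)=O` | intermediate
18 | hydroxy nosylamide (C1–NHNs; C9–OH) | `CC(=O)O[C@H]1C[C@@](C)(OC(C)=O)C[C@H]2C[C@](O)(C#CCCNS(=O)(=O)c3ccccc3[N+](=O)[O-])[C@]21CCCO` | intermediate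
19 | ten-membered N-nosyl azacycloalkyne cis-fused to the cyclobutanol at C5–C12 | `CC(=O)O[C@H]1C[C@@](C)(OC(C)=O)C[C@H]2C[C@]3(O)C#CCCN(S(=O)(=O)c4ccccc4[N+](=O)[O-])CCC[C@@]321` | intermediate
20 | vinylgold ketone (gold on C3, cis to C5) | `CC(=O)O[C@H]1C[C@@](C)(OC(C)=O)C[C@H]2CC(=O)/C3=C(/CCN(S(=O)(=O)c4ccccc4[N+](=O)[O-])CCC[C@@]321)[Au-][P+](c1ccc(cc1)C(F)(F)F)(c1ccc(cc1)C(F)(F)F)c1ccc(cc1)C(F)(F)F` | intermediate
21 | N-nosyl azonane enone (13β,15β-diacetate; C2 cis to C12) | `CC(=O)O[C@H]1C[C@@](C)(OC(C)=O)C[C@H]2CC(=O)/C3=C/CCN(S(=O)(=O)c4ccccc4[N+](=O)[O-])CCC[C@@]321` | intermediate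
22 | CNP0120442.1 | `CC(=O)O[C@H]1C[C@@](C)(OC(C)=O)C[C@H]2CC(=O)/C3=C/CCNCCC[C@@]321` | target

Total steps: 14. Longest linear sequence: 14 steps (1 → 22).

**Steps most likely to fail**

**Step 13.** The dialkyl alkyne may be activated too weakly. A 1,3-transposition of the hydroxyl group (Meyer–Schuster) or slow decomposition could then outrun the 1,2-shift.
- The fallback sets out from 19 and returns at 21.
- A stoichiometric iodonium source replaces the catalytic π-acid (N-iodosuccinimide, cat. PhI(OH)OTs, MeCN, 0 °C → rt). This is the halonium-induced ring expansion of 1-alkynylcycloalkanols, a known reaction type.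
- The same anti shift of C12 should give the β-iodo enone F1, with iodine on C3 cis to C5.
- Hydrodeiodination with retention of the alkene geometry (Pd(PPh3)4, HCO2H, Et3N, DMF, rt) then gives 21.

**Step 12.** Ring closure may lose to oligomerisation because of strain in the ten-membered transition state. The same would happen if addition in step 9 took the concave face and put the two arms trans.
- The fallback sets out from 15 and returns at 21, and it does not depend on the C5 configuration.
- The primary hydroxyl is acetylated (Ac2O, pyridine, 0 °C) to the tetraacetate F2, so that no free O–H or N–H near the alkyne can add to it.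
- The gold-catalysed ring expansion is run on this open-chain alkynylcyclobutanol under the conditions of step 13, giving the (E)-alkylidenecyclopentanone F3.
- K2CO3 in MeOH at 0 °C frees the two primary alcohols to give the diol F4.
- A double Fukuyama–Mitsunobu alkylation of 16 (PPh3, DIAD, toluene, high dilution) closes the azonane directly.

**Step 3.** The α-alkylated enone may add allene sluggishly. It may also give a trans-fused adduct that cannot be epimerised because C12 is quaternary.
- The fallback sets out from 1 and returns at 7, bypassing steps 1 and 2.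
- Enone 1 is irradiated with 6 under the same conditions to give the parent photoadduct F5. Its C12–H allows any trans-fused isomer to be epimerised to the cis isomer on basic alumina.
- C12–H is both α to the ketone and allylic. KN(SiMe3)2 (THF, −78 → −20 °C) should therefore form the extended dienolate.
- This dienolate is alkylated at C12 with 3-iodopropyl acetate from the convex α face, the only face that keeps the cis ring fusion.

Further compounds
F1 | step 13 | β-iodo enone (iodine on C3, cis to C5; N–Ns) | `CC(=O)O[C@H]1C[C@@](C)(OC(C)=O)C[C@H]2CC(=O)/C3=C(/CCN(S(=O)(=O)c4ccccc4[N+](=O)[O-])CCC[C@@]321)I`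
F2 | step 12 | tetraacetate of the alkynylcyclobutanol (C1, C9, C13, C15 acetates; C5–OH free) | `CC(=O)O[C@H]1C[C@@](C)(OC(C)=O)C[C@H]2C[C@](O)(C#CCCOC(C)=O)[C@]21CCCOC(C)=O`
F3 | step 12 | (E)-alkylidenecyclopentanone tetraacetate (open chain; C2 cis to C12) | `CC(=O)O[C@H]1C[C@@](C)(OC(C)=O)C[C@H]2CC(=O)/C(=C/CCOC(C)=O)[C@]21CCCOC(C)=O`
F4 | step 12 | (E)-alkylidenecyclopentanone C1,C9-diol 13β,15β-diacetate | `CC(=O)O[C@H]1C[C@@](C)(OC(C)=O)C[C@H]2CC(=O)/C(=C/CCO)[C@]21CCCO`
F5 | step 3 | parent photoadduct (cis-fused 4-methyl-8-methylidenebicyclo[4.2.0]octan-2-one; C12–H α) | `O=C1C[C@H](C)C[C@H]2CC(=C)[C@H]21`
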